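Ring A of the target is cut away from a furan: its C4 hydroxyl, C5 alkyl chain, C6 methoxy and C7 hydrogen in a row, fused to the furan ring through C3a–C7a, are the imprint of a ketene–ynol ether benzannulation. The precursor is a 2-furyl diazo ketone that already holds the C3 aldehyde as a dimethyl acetal and the C2 aryl group as a silyl ether; irradiated with a methyl ynol ether carrying the silylated side chain, it should undergo Wolff rearrangement, (2+2) cycloaddition, ring opening and electrocyclisation onto the neighbouring furan carbon, forming four C–C bonds and the fully substituted benzofuran in one operation. One deprotection finishes the synthesis.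

Key step: step 8

Remark: the target is achiral, so no stereocentre has to be set; the aryl phenol is carried as a triisopropylsilyl ether (no hydrogenolysis next to a benzylic acetal, no benzyl ether under light, no directed lithiation between the two aryl oxygens), and (3-formylfuran-2-yl)boronic acid is taken as a purchasable building block.

Step 1
Reactants: 1 4-bromo-3-methoxyphenol
Product: 2 (4-bromo-3-methoxyphenoxy)tri(propan-2-yl)silane
Conditions: i-Pr3SiCl, imidazole, DMF, rt
Reagents that add atoms: chlorotri(propan-2-yl)silane, CC(C)[Si](Cl)(C(C)C)C(C)C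
Why: Imidazole-promoted silylation of the phenol should be clean, and the bulky aryl silyl ether is chosen because it tolerates aqueous phosphate, catalytic acid, organolithium and amide bases and near-ultraviolet light, shields the arene C–H between the two oxygens, and leaves at the end with fluoride.

Step 2
Reactants: 2 (4-bromo-3-methoxyphenoxy)tri(propan-2-yl)silane, 3 (3-formylfuran-2-yl)boronic acid
Product: 4 2-(2-methoxy-4-{[tri(propan-2-yl)silyl]oxy}phenyl)furan-3-carbaldehyde
Conditions: Pd(OAc)2 (cat.), SPhos (2-dicyclohexylphosphino-2',6'-dimethoxybiphenyl, cat.), K3PO4, toluene/H2O, 60 °C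
Reagents that add atoms: none
Why: Suzuki–Miyaura coupling should join the rings exactly at furan C2 because the boron atom marks that carbon, and the electron-rich biarylphosphine should keep oxidative addition into the ortho-methoxy aryl bromide and transmetalation faster than protodeboronation of the furylboronic acid.

Step 3
Reactants: 4 2-(2-methoxy-4-{[tri(propan-2-yl)silyl]oxy}phenyl)furan-3-carbaldehyde
Product: 5 {4-[3-(dimethoxymethyl)furan-2-yl]-3-methoxyphenoxy}tri(propan-2-yl)silane
Conditions: HC(OMe)3, MeOH, p-TsOH·H2O (cat.), rt; Et3N quench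
Reagents that add atoms: trimethyl orthoformate, COC(OC)OC; methanol, CO
Why: Acid-catalysed acetalisation, driven to completion by the orthoformate as water scavenger, should mask the aldehyde for the organolithium and enolate steps, and the 2-arylfuran and the aryl silyl ether tolerate catalytic sulfonic acid at room temperature.

Step 4
Reactants: 5 {4-[3-(dimethoxymethyl)furan-2-yl]-3-methoxyphenoxy}tri(propan-2-yl)silane
Product: 8 1-[4-(dimethoxymethyl)-5-(2-methoxy-4-{[tri(propan-2-yl)silyl]oxy}phenyl)furan-2-yl]ethan-1-one, via furyllithium 6 (not isolated), via tetrahedral lithium adduct 7 (not isolated)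
Conditions: n-BuLi, THF, −78 → −20 °C; MeC(O)N(OMe)Me, −78 → 0 °C; aq. NH4Cl
Reagents that add atoms: N-methoxy-N-methylacetamide, CC(=O)N(C)OC; n-butyllithium, [Li]CCCC (its lithium is carried only by 6 and 7)
Why: Deprotonative lithiation should take place at furan C5, the only free position next to the ring oxygen and the most acidic C–H (the arene C–H between the oxygens is screened by the bulky silyl ether), and acylation by the N-methoxy-N-methylamide should stop at the ketone because the chelated adduct 7 survives until the quench.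

Step 5
Reactants: 8 1-[4-(dimethoxymethyl)-5-(2-methoxy-4-{[tri(propan-2-yl)silyl]oxy}phenyl)furan-2-yl]ethan-1-one
Product: 11 2-diazo-1-[4-(dimethoxymethyl)-5-(2-methoxy-4-{[tri(propan-2-yl)silyl]oxy}phenyl)furan-2-yl]ethan-1-one, via lithium enolate 9 (not isolated), via trifluoroacetyl diketone 10 (not isolated)
Conditions: LiN(SiMe3)2, THF, −78 °C; CF3CO2CH2CF3; cold aq. NaH2PO4 work-up; then MsN3, Et3N, H2O, MeCN, rt
Reagents that add atoms: methanesulfonyl azide, CS(=O)(=O)N=[N+]=[N-]; 2,2,2-trifluoroethyl trifluoroacetate, O=C(OCC(F)(F)F)C(F)(F)F (its trifluoroacetyl group is carried only by 10); lithium bis(trimethylsilyl)amide, [Li]N([Si](C)(C)C)[Si](C)(C)C (its lithium is carried only by 9)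
Why: In this detrifluoroacetylative diazo transfer the lithium enolate of the methyl ketone undergoes Claisen trifluoroacetylation and the activated diketone then accepts N2 from the sulfonyl azide with loss of the trifluoroacetyl group as its N-sulfonyl amide, all under basic or buffered conditions that acetal and silyl ether tolerate.

Step 6
Reactants: 12 4-bromo-2-methylbutan-2-ol
Product: 13 [(4-bromo-2-methylbutan-2-yl)oxy]triethylsilane
Conditions: Et3SiOTf, 2,6-lutidine, CH2Cl2, 0 °C
Reagents that add atoms: triethylsilyl trifluoromethanesulfonate, CC[Si](CC)(CC)OS(=O)(=O)C(F)(F)F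
Why: The hindered tertiary alcohol should be silylated by the silyl triflate with a hindered pyridine base without touching the primary bromide, and the silyl ether keeps the hydroxyl group from quenching the acetylide and from adding to ketenes later.

Step 7
Reactants: 14 2-chloro-1,1-dimethoxyethane, 13 [(4-bromo-2-methylbutan-2-yl)oxy]triethylsilane
Product: 16 triethyl[(6-methoxy-2-methylhex-5-yn-2-yl)oxy]silane, via lithium methoxyacetylide 15 (not isolated)
Conditions: LiNEt2 (3 equiv per 14), THF, 0 °C; then 13, DMPU, −78 °C → rt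
Reagents that add atoms: lithium diethylamide, [Li]N(CC)CC (its lithium is carried only by 15)
Why: Three equivalents of lithium amide should convert the chloroacetal by loss of methanol, loss of HCl and deprotonation into lithium methoxyacetylide, which should displace the unhindered primary bromide in an SN2 alkylation at carbon once the dipolar cosolvent breaks up its aggregates.

Step 8
Reactants: 11 2-diazo-1-[4-(dimethoxymethyl)-5-(2-methoxy-4-{[tri(propan-2-yl)silyl]oxy}phenyl)furan-2-yl]ethan-1-one, 16 triethyl[(6-methoxy-2-methylhex-5-yn-2-yl)oxy]silane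
Product: 21 3-(dimethoxymethyl)-6-methoxy-2-(2-methoxy-4-{[tri(propan-2-yl)silyl]oxy}phenyl)-5-{3-methyl-3-[(triethylsilyl)oxy]butyl}-1-benzofuran-4-ol, via furylketene 17 (not isolated), via cyclobutenone 18 (not isolated), via dienylketene 19 (not isolated), via cyclohexadienone 20 (not isolated)
Conditions: 16 (1.5 equiv), hν (350 nm, Pyrex), ClCH2CH2Cl, rt; then 80 °C in the dark
Reagents that add atoms: none
Why: Excitation of diazo ketone 11 expels N2 and the furyl group migrates from the carbonyl carbon to the former diazo carbon (Wolff rearrangement), giving furylketene 17, whose central carbon is attacked by the alkyne carbon of 16 remote from the methoxy group in a (2+2) cycloaddition that yields cyclobutenone 18. In the dark at 80 °C, 18 opens reversibly by a four-electron conrotatory electrocyclic reaction to dienylketene 19, and the isomer with the furyl group cis to the ketene arm closes ring A through a six-electron disrotatory electrocyclisation onto furan C3 (bond C3a–C4), the resulting dienone 20 tautomerising to phenol 21. The closest known reaction type is the photochemical diazo ketone variant of the Danheiser benzannulation, established for aryl and heteroaryl diazo ketones with alkoxy- and siloxyalkynes, of which this 2-furyl substrate is an untested member. Atom by atom, the ketene carbonyl becomes C4–OH, the two alkyne carbons become C5 (chain) and C6 (OMe), the diazo carbon becomes C7–H and furan C2 and C3 become C7a and C3a; no stereocentre is left, those of 18 and 20 being transient and racemic. The step needs the right orientation in the (2+2) event, which the polarised ynol ether secures, and ring closure at a single site, which is secured because C3 is the only furan carbon adjacent to the ketene-bearing C2. Light near 350 nm addresses the conjugated diazo ketone and not the protecting groups, and a methyl ynol ether has no β-hydrogen for retro-ene fragmentation at 80 °C.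

Step 9
Reactants: 21 3-(dimethoxymethyl)-6-methoxy-2-(2-methoxy-4-{[tri(propan-2-yl)silyl]oxy}phenyl)-5-{3-methyl-3-[(triethylsilyl)oxy]butyl}-1-benzofuran-4-ol
Product: 23 4-hydroxy-2-(4-hydroxy-2-methoxyphenyl)-5-(3-hydroxy-3-methylbutyl)-6-methoxy-1-benzofuran-3-carbaldehyde, via phenol 22 (not isolated)
Conditions: n-Bu4NF (1.5 equiv), THF, 0 °C; then aq. HCl (1 mol/L), 0 °C → rt
Reagents that add atoms: water, O
Why: Fluoride should cleave the aryl silyl ether to phenol 22, and after acidification of the same flask dilute aqueous acid should hydrolyse the acetal (made labile by the electron-rich benzofuran) and solvolyse the triethylsilyl ether, while acid this weak at room temperature should not ionise the tertiary alcohol, so closure of the side chain onto the C4 phenol to a chroman is not expected.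

Compound list

1 | 4-bromo-3-methoxyphenol | COc1cc(O)ccc1Br | starting material
2 | (4-bromo-3-methoxyphenoxy)tri(propan-2-yl)silane | COc1cc(O[Si](C(C)C)(C(C)C)C(C)C)ccc1Br | intermediate
3 | (3-formylfuran-2-yl)boronic acid | O=Cc1ccoc1B(O)O | starting material
4 | 2-(2-methoxy-4-{[tri(propan-2-yl)silyl]oxy}phenyl)furan-3-carbaldehyde | COc1cc(O[Si](C(C)C)(C(C)C)C(C)C)ccc1-c1occc1C=O | intermediate
5 | {4-[3-(dimethoxymethyl)furan-2-yl]-3-methoxyphenoxy}tri(propan-2-yl)silane | COc1cc(O[Si](C(C)C)(C(C)C)C(C)C)ccc1-c1occc1C(OC)OC | intermediate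
6 | [4-(dimethoxymethyl)-5-(2-methoxy-4-{[tri(propan-2-yl)silyl]oxy}phenyl)furan-2-yl]lithium | COc1cc(O[Si](C(C)C)(C(C)C)C(C)C)ccc1-c1oc([Li])cc1C(OC)OC | intermediate (not isolated)
7 | lithium 1-[4-(dimethoxymethyl)-5-(2-methoxy-4-{[tri(propan-2-yl)silyl]oxy}phenyl)furan-2-yl]-1-[methoxy(methyl)amino]ethan-1-olate | COc1cc(O[Si](C(C)C)(C(C)C)C(C)C)ccc1-c1oc(C(C)(O[Li])N(C)OC)cc1C(OC)OC | intermediate (not isolated)
8 | 1-[4-(dimethoxymethyl)-5-(2-methoxy-4-{[tri(propan-2-yl)silyl]oxy}phenyl)furan-2-yl]ethan-1-one | COc1cc(O[Si](C(C)C)(C(C)C)C(C)C)ccc1-c1oc(C(C)=O)cc1C(OC)OC | intermediate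
9 | lithium 1-[4-(dimethoxymethyl)-5-(2-methoxy-4-{[tri(propan-2-yl)silyl]oxy}phenyl)furan-2-yl]ethen-1-olate | COc1cc(O[Si](C(C)C)(C(C)C)C(C)C)ccc1-c1oc(C(=C)O[Li])cc1C(OC)OC | intermediate (not isolated)
10 | 1-[4-(dimethoxymethyl)-5-(2-methoxy-4-{[tri(propan-2-yl)silyl]oxy}phenyl)furan-2-yl]-4,4,4-trifluorobutane-1,3-dione | COc1cc(O[Si](C(C)C)(C(C)C)C(C)C)ccc1-c1oc(C(=O)CC(=O)C(F)(F)F)cc1C(OC)OC | intermediate (not isolated)
11 | 2-diazo-1-[4-(dimethoxymethyl)-5-(2-methoxy-4-{[tri(propan-2-yl)silyl]oxy}phenyl)furan-2-yl]ethan-1-one | COc1cc(O[Si](C(C)C)(C(C)C)C(C)C)ccc1-c1oc(C(=O)C=[N+]=[N-])cc1C(OC)OC | intermediate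
12 | 4-bromo-2-methylbutan-2-ol | CC(C)(O)CCBr | starting material
13 | [(4-bromo-2-methylbutan-2-yl)oxy]triethylsilane | CC[Si](CC)(CC)OC(C)(C)CCBr | intermediate
14 | 2-chloro-1,1-dimethoxyethane (chloroacetaldehyde dimethyl acetal) | COC(CCl)OC | starting material
15 | (methoxyethynyl)lithium (lithium methoxyacetylide) | [Li]C#COC | intermediate (not isolated)
16 | triethyl[(6-methoxy-2-methylhex-5-yn-2-yl)oxy]silane | COC#CCCC(C)(C)O[Si](CC)(CC)CC | intermediate
17 | 2-[4-(dimethoxymethyl)-5-(2-methoxy-4-{[tri(propan-2-yl)silyl]oxy}phenyl)furan-2-yl]ethen-1-one | COc1cc(O[Si](C(C)C)(C(C)C)C(C)C)ccc1-c1oc(C=C=O)cc1C(OC)OC | intermediate (not isolated)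
18 | 4-[4-(dimethoxymethyl)-5-(2-methoxy-4-{[tri(propan-2-yl)silyl]oxy}phenyl)furan-2-yl]-3-methoxy-2-{3-methyl-3-[(triethylsilyl)oxy]butyl}cyclobut-2-en-1-one (racemic) | O=C1C(CCC(C)(C)O[Si](CC)(CC)CC)=C(OC)C1c1cc(C(OC)OC)c(-c2ccc(O[Si](C(C)C)(C(C)C)C(C)C)cc2OC)o1 | intermediate (not isolated)
19 | (3E)-4-[4-(dimethoxymethyl)-5-(2-methoxy-4-{[tri(propan-2-yl)silyl]oxy}phenyl)furan-2-yl]-3-methoxy-2-{3-methyl-3-[(triethylsilyl)oxy]butyl}buta-1,3-dien-1-one | O=C=C(CCC(C)(C)O[Si](CC)(CC)CC)/C(OC)=C\c1cc(C(OC)OC)c(-c2ccc(O[Si](C(C)C)(C(C)C)C(C)C)cc2OC)o1 | intermediate (not isolated)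
20 | 3-(dimethoxymethyl)-6-methoxy-2-(2-methoxy-4-{[tri(propan-2-yl)silyl]oxy}phenyl)-5-{3-methyl-3-[(triethylsilyl)oxy]butyl}-1-benzofuran-4(3aH)-one (racemic) | O=C1C(CCC(C)(C)O[Si](CC)(CC)CC)=C(OC)C=C2OC(-c3ccc(O[Si](C(C)C)(C(C)C)C(C)C)cc3OC)=C(C(OC)OC)C12 | intermediate (not isolated)
21 | 3-(dimethoxymethyl)-6-methoxy-2-(2-methoxy-4-{[tri(propan-2-yl)silyl]oxy}phenyl)-5-{3-methyl-3-[(triethylsilyl)oxy]butyl}-1-benzofuran-4-ol | COc1cc(O[Si](C(C)C)(C(C)C)C(C)C)ccc1-c1oc2cc(OC)c(CCC(C)(C)O[Si](CC)(CC)CC)c(O)c2c1C(OC)OC | intermediate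
22 | 3-(dimethoxymethyl)-2-(4-hydroxy-2-methoxyphenyl)-6-methoxy-5-{3-methyl-3-[(triethylsilyl)oxy]butyl}-1-benzofuran-4-ol | COc1cc(O)ccc1-c1oc2cc(OC)c(CCC(C)(C)O[Si](CC)(CC)CC)c(O)c2c1C(OC)OC | intermediate (not isolated)
23 | 4-hydroxy-2-(4-hydroxy-2-methoxyphenyl)-5-(3-hydroxy-3-methylbutyl)-6-methoxy-1-benzofuran-3-carbaldehyde | COc1cc(O)ccc1-c1oc2cc(OC)c(CCC(C)(C)O)c(O)c2c1C=O | target

Total step count: 9 steps.
Longest linear sequence: 7 steps (steps 1, 2, 3, 4, 5, 8 and 9); steps 6 and 7 form the two-step side branch.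

Steps most likely to fail

Step 8 (benzannulation). The extended arylfuran chromophore may shed its excitation without losing N2 or undergo secondary photoreactions, the keto carbene may add to the ynol ether instead of rearranging, and the ketene may dimerise or acylate the product phenol before it meets the alkyne. The fallback generates the same ketene thermally and separates the two stages; it sets out from 11 and comes back to the route at 21. Silver-catalysed Wolff rearrangement of 11 in wet THF (PhCO2Ag cat., Et3N, THF/H2O, rt, dark) should give 2-[4-(dimethoxymethyl)-5-(2-methoxy-4-{[tri(propan-2-yl)silyl]oxy}phenyl)furan-2-yl]acetic acid F1. Treatment with 1-chloro-N,N,2-trimethylprop-1-en-1-amine in CH2Cl2 at 0 °C, which releases no HCl, should give 2-[4-(dimethoxymethyl)-5-(2-methoxy-4-{[tri(propan-2-yl)silyl]oxy}phenyl)furan-2-yl]acetyl chloride F2. Slow addition of F2 to Et3N and an excess of 16 in CH2Cl2 at rt should form ketene 17 by dehydrochlorination and trap it as cyclobutenone 18, which is freed from the ammonium salt and then heated in toluene at 80–100 °C to give 21 by way of 19 and 20.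

Step 7 (acetylide alkylation). The SN2 displacement by the aggregated, weakly nucleophilic alkoxyacetylide may be slower than dehydrobromination of 13, N-alkylation of the liberated diethylamine or decay of the acetylide on warming. The fallback uses a far more reactive allylic electrophile and installs the tertiary alcohol after ring A is built; it sets out from 14 (through acetylide 15) and from 11 and comes back to the route at 23.
- Alkylation: 15 with 1-bromo-3-methylbut-2-ene (SMILES CC(C)=CCBr) in THF, −78 → 0 °C, without cosolvent, should give 1-methoxy-5-methylhex-4-en-1-yne F3.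
- Benzannulation: 11 with F3 under the conditions of step 8 should pass through 17, the prenyl cyclobutenone F4, the prenyl dienylketene F5 and the prenyl dienone F6 to the 5-prenyl phenol F7.
- Mukaiyama hydration (Mn(dpm)3 cat., PhSiH3, O2, i-PrOH, rt) should give the tertiary alcohol F8; this neutral hydrogen-atom-transfer process puts the hydroxyl group on the tertiary carbon and offers no cationic path to a chroman.
- Deprotection as in step 9 should give the target 23 by way of the desilylated acetal F9.

Step 2 (Suzuki–Miyaura coupling). Base-promoted protodeboronation of the electron-poor 2-furylboronic acid may outrun transmetalation, returning furan-3-carbaldehyde and unreacted 2. The fallback reverses the polarity of the coupling; it sets out from 2 and comes back to the route at 4. Miyaura borylation of 2 (bis(pinacolato)diboron, PdCl2(dppf) cat., KOAc, dioxane, 90 °C) should give the stable [3-methoxy-4-(4,4,5,5-tetramethyl-1,3,2-dioxaborolan-2-yl)phenoxy]tri(propan-2-yl)silane F10. Coupling of F10 with purchased 2-bromofuran-3-carbaldehyde (SMILES O=Cc1ccoc1Br) under Pd(PPh3)4 (cat.), aq. Na2CO3, DME, 80 °C should give 4.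

Further compounds

F1 | step 8 | 2-[4-(dimethoxymethyl)-5-(2-methoxy-4-{[tri(propan-2-yl)silyl]oxy}phenyl)furan-2-yl]acetic acid | COc1cc(O[Si](C(C)C)(C(C)C)C(C)C)ccc1-c1oc(CC(=O)O)cc1C(OC)OC
F2 | step 8 | 2-[4-(dimethoxymethyl)-5-(2-methoxy-4-{[tri(propan-2-yl)silyl]oxy}phenyl)furan-2-yl]acetyl chloride | COc1cc(O[Si](C(C)C)(C(C)C)C(C)C)ccc1-c1oc(CC(=O)Cl)cc1C(OC)OC
F3 | step 7 | 1-methoxy-5-methylhex-4-en-1-yne | COC#CCC=C(C)C
F4 | step 7 | 4-[4-(dimethoxymethyl)-5-(2-methoxy-4-{[tri(propan-2-yl)silyl]oxy}phenyl)furan-2-yl]-3-methoxy-2-(3-methylbut-2-en-1-yl)cyclobut-2-en-1-one (racemic) | O=C1C(CC=C(C)C)=C(OC)C1c1cc(C(OC)OC)c(-c2ccc(O[Si](C(C)C)(C(C)C)C(C)C)cc2OC)o1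
F5 | step 7 | (3E)-4-[4-(dimethoxymethyl)-5-(2-methoxy-4-{[tri(propan-2-yl)silyl]oxy}phenyl)furan-2-yl]-3-methoxy-2-(3-methylbut-2-en-1-yl)buta-1,3-dien-1-one | O=C=C(CC=C(C)C)/C(OC)=C\c1cc(C(OC)OC)c(-c2ccc(O[Si](C(C)C)(C(C)C)C(C)C)cc2OC)o1
F6 | step 7 | 3-(dimethoxymethyl)-6-methoxy-2-(2-methoxy-4-{[tri(propan-2-yl)silyl]oxy}phenyl)-5-(3-methylbut-2-en-1-yl)-1-benzofuran-4(3aH)-one (racemic) | O=C1C(CC=C(C)C)=C(OC)C=C2OC(-c3ccc(O[Si](C(C)C)(C(C)C)C(C)C)cc3OC)=C(C(OC)OC)C12
F7 | step 7 | 3-(dimethoxymethyl)-6-methoxy-2-(2-methoxy-4-{[tri(propan-2-yl)silyl]oxy}phenyl)-5-(3-methylbut-2-en-1-yl)-1-benzofuran-4-ol | COc1cc(O[Si](C(C)C)(C(C)C)C(C)C)ccc1-c1oc2cc(OC)c(CC=C(C)C)c(O)c2c1C(OC)OC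
F8 | step 7 | 3-(dimethoxymethyl)-5-(3-hydroxy-3-methylbutyl)-6-methoxy-2-(2-methoxy-4-{[tri(propan-2-yl)silyl]oxy}phenyl)-1-benzofuran-4-ol | COc1cc(O[Si](C(C)C)(C(C)C)C(C)C)ccc1-c1oc2cc(OC)c(CCC(C)(C)O)c(O)c2c1C(OC)OC
F9 | step 7 | 3-(dimethoxymethyl)-2-(4-hydroxy-2-methoxyphenyl)-5-(3-hydroxy-3-methylbutyl)-6-methoxy-1-benzofuran-4-ol | COc1cc(O)ccc1-c1oc2cc(OC)c(CCC(C)(C)O)c(O)c2c1C(OC)OC
F10 | step 2 | [3-methoxy-4-(4,4,5,5-tetramethyl-1,3,2-dioxaborolan-2-yl)phenoxy]tri(propan-2-yl)silane | COc1cc(O[Si](C(C)C)(C(C)C)C(C)C)ccc1B1OC(C)(C)C(C)(C)O1
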